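## The problem

Target 14 is a 3,3′-linked pair of 4-(4-hydroxyphenyl)chroman-2-ones. Ring A is 5,7-dihydroxylated, ring B carries hydroxyls at C5′, C6′, C7′ and C8′, and C2–C3–C3′–C2′ is a 2,3-disubstituted succinate tied into two aryl δ-lactones, so the central bond joins two tertiary carbons, each next to a diarylmethine (C4, C4′). The four contiguous stereocentres are 3S,4R,3′S,4′R: both halves have the same sense, and in each lactone the C3 substituent is cis to the C4 aryl group. That cis arrangement should be the less stable one, because the peri oxygen at C5/C5′ holds the 4-aryl group pseudo-axial and the trans isomer puts the C3 substituent anti to it. H-3 and H-3′ are α to aryl esters, so any base can move cis to trans. C4 and C4′ carry no acidic hydrogen and are the fixed points from which C3 and C3′ must be set, late and under kinetic control. The two halves differ only by the oxygens at C6′ and C8′, so a union at C3–C3′ is a cross-coupling of two nearly identical partners. The aryl lactones are open to hydrolysis, aminolysis and ketene formation from their enolates, and free ring B (five oxygens) is oxidised by air, so the eight phenols stay masked until a last, non-basic step. The feature that makes the key step possible is this: C3 and C3′ are each the α-carbon of a lactone carbonyl (C2, C2′) and each stands next to a C4/C4′ aryl group fixed pseudo-axial by the C5/C5′ oxygen, and in 14 both H-3 and H-3′ lie on the ring face opposite that aryl group, the face from which a proton reaches the planar enolate carbon.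

## Retrosynthesis

14 to 12. The eight O–CH3 bonds are cut. Methyl ethers survive bromination, hot methoxide, amide bases and the copper oxidant, and their removal with BBr3 is acidic, which the base-labile cis centres tolerate. 12 has the full skeleton and stereochemistry but is stable to air.

12 to 10 (through 11). The C3–H and C3′–H bonds are cut. The C–C bond formation is not asked to deliver the cis relationship; it cannot, since a new bond at C3 also forms anti to the aryl group and gives trans. Instead both C3 centres are made trigonal in the bis-enolate 11 and then protonated. Any C3/C3′ stereoisomer of the dimer serves, so the precursor 10 is stereochemically undemanding. The forward reaction must deliver both protons anti to the aryl groups with no proton exchange afterwards.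

10 to 3 and 7. The C3–C3′ bond is cut, giving two lactone enolates (8 and 9) for an oxidative cross-coupling that copies a plausible oxidative α,α′-dimerisation of two 4-arylchromanone units. Each partner is half the size and already carries its C4 stereocentre. The stereochemical outcome at C3 does not matter; cross-selectivity is bought with an excess of the cheaper partner 3.

7 to 4 to 3. The C6–O and C8–O bonds of ring B are cut. Ring B is ring A plus oxygen at its only two free positions, so 7 is made from 3 by dibromination (4) and copper-mediated methoxylation. One asymmetric reaction then supplies C4 and C4′ with the same sense, which the like configuration of the two halves requires. A separately built tetraoxygenated coumarin would cost several steps and a second asymmetric step.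

3 to 1 and 2. The C4–aryl bond is cut. Rhodium-catalysed asymmetric 1,4-addition of boronic acid 2 to coumarin 1 sets the only catalyst-controlled stereocentre of the route; both materials are commercial.

## Roads not taken

Alternative 1: the most obvious cut is the classical one for 4-arylchromanones (phenol plus cinnamic acid), applied twice. It cuts C4–C4a and O1–C2 in ring A and the primed pair in ring B, leading to (2E,3E)-2,3-bis(4-hydroxybenzylidene)succinic acid A1 and the two polyphenols. The forward key step is an acid-mediated double hydroarylation–lactonisation. The chosen plan is better for four reasons. In A1 protonation at C3 precedes bond formation at C4, and the cationic ring closure places the C3 substituent anti to the aryl group (allylic strain in the benzylic cation), giving trans. The products form as free phenols and cannot then be corrected through enolates. Nothing sets absolute configuration. Two different arenes must add to two equivalent sites, and the ring B arene would have to be handled as a free pentaoxygenated benzene.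

Alternative 2: cut the four C–H bonds at C3, C4, C3′ and C4′, giving the flat bicoumarin A2, which could be assembled from a succinate and two 2-hydroxybenzophenones by twofold Perkin-type condensation. The forward key step is two syn-hydrogenations, which would guarantee cis in each ring. The chosen plan is better because both double bonds of A2 are tetrasubstituted and sit on a tetra-ortho-substituted axis. The sense of addition at the second ring relative to the first depends on rotamers about C3–C3′ and cannot be predicted. No catalyst class reliably sets absolute configuration at such coumarin double bonds, whereas the chosen route takes it from a conjugate addition with close precedent, at a similar step count.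

Alternative 3: cut C3–C4 and O1–C2 (and the primed pair) and build each lactone by a catalyst-controlled [4+2] annulation of a carbene-bound enolate, derived from a four-carbon succinyl unit, with an ortho-quinone methide such as A3, one ring after the other. The forward key step is an endo-selective hetero-Diels–Alder reaction that would give cis rings directly. The chosen plan is better because quinone methides with a methoxy group next to the methide carbon have ill-defined geometry, and the cis/trans outcome follows that geometry. The second annulation would need an enolate substituted by the whole first ring. Each quinone methide also needs its own multistep precursor, so the run-up is longer than the whole chosen route.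

Key step: step 5

Remark: 10 is drawn as the trans,trans isomer expected from the coupling; its configuration at C3 and C3′ is erased in step 5, so any C3/C3′ epimer formed with it is carried forward.

## Route

Step 1
Reactants: 1 5,7-dimethoxy-2H-chromen-2-one; 2 4-methoxyphenylboronic acid
Product: 3 (4R)-5,7-dimethoxy-4-(4-methoxyphenyl)chroman-2-one
Conditions: Rh(acac)(C2H4)2 (3 mol %), (R)-Segphos (3.3 mol %), 2 (5 equiv), 1,4-dioxane/H2O 10:1, 60 °C
Reagents that add atoms: none
Why: Hayashi–Miyaura asymmetric 1,4-addition of an arylboronic acid to a coumarin; the aryl–rhodium species adds to C4 on the face chosen by the ligand, and water protonates the oxa-π-allyl rhodium; by analogy with simpler coumarins (R)-Segphos should give the 4R product, and the other ligand enantiomer is available if the sense proves reversed.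

Step 2
Reactants: 3 (4R)-5,7-dimethoxy-4-(4-methoxyphenyl)chroman-2-one
Product: 4 (4R)-6,8-dibromo-5,7-dimethoxy-4-(4-methoxyphenyl)chroman-2-one
Conditions: NBS (2.1 equiv), MeCN, 0 °C to rt, dark
Reagents that add atoms: N-bromosuccinimide, O=C1CCC(=O)N1Br
Why: Electrophilic aromatic bromination; C6 and C8 are the only free positions of the trioxygenated ring A and are far more nucleophilic than the anisyl ring; C4 is not touched.

Step 3
Reactants: 4 (4R)-6,8-dibromo-5,7-dimethoxy-4-(4-methoxyphenyl)chroman-2-one
Product: 7 (4R)-5,6,7,8-tetramethoxy-4-(4-methoxyphenyl)chroman-2-one, via ring-opened dibromo ester sodium phenoxide 5 (not isolated), via ring-opened tetramethoxy phenol ester 6 (not isolated)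
Conditions: NaOMe (10 equiv, in MeOH), CuI (30 mol %), DMF, 110 °C, sealed; aq. HCl work-up; then p-TsOH·H2O (10 mol %), toluene, reflux
Reagents that add atoms: sodium methoxide, [Na+].[O-]C
Why: Ullmann-type copper-catalysed methoxylation of aryl bromides, the classical route from bromophenols to methoxyphenols; methoxide first opens the lactone to phenoxide ester 5, both C–Br bonds are exchanged for C–OMe, and acid re-closes the six-membered lactone from 6 with loss of methanol; C4 has no acidic hydrogen and keeps its configuration.

Step 4
Reactants: 3 (4R)-5,7-dimethoxy-4-(4-methoxyphenyl)chroman-2-one; 7 (4R)-5,6,7,8-tetramethoxy-4-(4-methoxyphenyl)chroman-2-one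
Product: 10 (3R,3′R,4R,4′R)-5,5′,6′,7,7′,8′-hexamethoxy-4,4′-bis(4-methoxyphenyl)-[3,3′-bichromane]-2,2′-dione, via lithium enolate of the ring A monomer 8 (not isolated), via lithium enolate of the ring B monomer 9 (not isolated)
Conditions: 3 (3 equiv), 7 (1 equiv), LiN(SiMe3)2 (4.2 equiv), THF, −78 °C; then Cu(O2CCH(Et)nBu)2 (4.4 equiv), −78 to 0 °C
Reagents that add atoms: none
Why: Oxidative coupling of lithium ester enolates by a divalent copper carboxylate; one-electron oxidation gives α-lactone radicals that join at C3/C3′, each new bond forming anti to the pseudo-axial C4 aryl group (trans,trans expected, erased in step 5). The threefold excess of the cheaper 3 should channel most of 7 into the cross-product; the homodimers are removed by chromatography.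

Step 5
Reactants: 10 (3R,3′R,4R,4′R)-5,5′,6′,7,7′,8′-hexamethoxy-4,4′-bis(4-methoxyphenyl)-[3,3′-bichromane]-2,2′-dione
Product: 12 (3S,3′S,4R,4′R)-5,5′,6′,7,7′,8′-hexamethoxy-4,4′-bis(4-methoxyphenyl)-[3,3′-bichromane]-2,2′-dione, via dilithium bis-enolate 11 (not isolated)
Conditions: LiN(iPr)2 (3.0 equiv), THF, −78 to −45 °C; then transfer by cannula into AcOH (10 equiv) in THF, −78 °C
Reagents that add atoms: none
Why: The amide base removes H-3 and H-3′ to give the succinate-type bis-enolate 11, in which C3 and C3′ are trigonal and the configuration left by step 4 is erased; transfer into excess acetic acid then protonates both carbons irreversibly. The closest known reaction type is the kinetic protonation of cyclic enolates that carry an adjacent substituent, which gives the less stable cis-2,3-disubstituted product. No ring is closed. Each new stereocentre is controlled by its neighbour: the enolised lactone ring is nearly planar, the C4/C4′ aryl group stands perpendicular to it (held there by the C5/C5′ methoxy group), so the proton arrives on the opposite face and the C3–C3′ bond ends cis to the aryl group in both rings. Because C4 and C4′ are both R, the two protonations give 3S and 3′S without any separate control of the relation between the halves. The step needs facial selectivity in two C-protonations and no proton exchange between product and remaining enolate; the aryl shielding should secure the first and the inverse quench into excess acid at −78 °C the second. The process is convergent, since a ring that is enolised again returns cis, so incomplete double deprotonation can be driven to completion by repetition.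

Step 6
Reactants: 12 (3S,3′S,4R,4′R)-5,5′,6′,7,7′,8′-hexamethoxy-4,4′-bis(4-methoxyphenyl)-[3,3′-bichromane]-2,2′-dione
Product: 14 (3S,3′S,4R,4′R)-5,5′,6′,7,7′,8′-hexahydroxy-4,4′-bis(4-hydroxyphenyl)-[3,3′-bichromane]-2,2′-dione, via octakis(dibromoboryl) ether 13 (not isolated)
Conditions: BBr3 (24 equiv), CH2Cl2, −78 to 0 °C; then degassed H2O/MeOH, 0 °C, under argon
Reagents that add atoms: none
Why: Lewis-acid cleavage of aryl methyl ethers (bromide attack on the methyl group of the boron-bound ether), with hydrolysis of the aryl borates on work-up; the medium is acidic throughout, so the base-labile C3/C3′ centres should hold. If a lactone opens it can only re-close to the same ring, because both arenes are symmetric about their C4a–C7 axes.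

## Compound list

1 | 5,7-dimethoxy-2H-chromen-2-one | O=C1C=Cc2c(OC)cc(OC)cc2O1 | starting material
2 | 4-methoxyphenylboronic acid | OB(O)c1ccc(OC)cc1 | starting material
3 | (4R)-5,7-dimethoxy-4-(4-methoxyphenyl)chroman-2-one | O=C1Oc2cc(OC)cc(OC)c2[C@@H](c2ccc(OC)cc2)C1 | intermediate
4 | (4R)-6,8-dibromo-5,7-dimethoxy-4-(4-methoxyphenyl)chroman-2-one | O=C1Oc2c(Br)c(OC)c(Br)c(OC)c2[C@@H](c2ccc(OC)cc2)C1 | intermediate
5 | sodium 2,4-dibromo-3,5-dimethoxy-6-[(1R)-3-methoxy-1-(4-methoxyphenyl)-3-oxopropyl]phenolate | [Na+].[O-]c1c(Br)c(OC)c(Br)c(OC)c1[C@@H](c1ccc(OC)cc1)CC(=O)OC | intermediate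
6 | methyl (3R)-3-(2-hydroxy-3,4,5,6-tetramethoxyphenyl)-3-(4-methoxyphenyl)propanoate | Oc1c(OC)c(OC)c(OC)c(OC)c1[C@@H](c1ccc(OC)cc1)CC(=O)OC | intermediate
7 | (4R)-5,6,7,8-tetramethoxy-4-(4-methoxyphenyl)chroman-2-one | O=C1Oc2c(OC)c(OC)c(OC)c(OC)c2[C@@H](c2ccc(OC)cc2)C1 | intermediate
8 | lithium (4R)-5,7-dimethoxy-4-(4-methoxyphenyl)-4H-chromen-2-olate | [Li+].[O-]C1=C[C@H](c2ccc(OC)cc2)c2c(OC)cc(OC)cc2O1 | intermediate
9 | lithium (4R)-5,6,7,8-tetramethoxy-4-(4-methoxyphenyl)-4H-chromen-2-olate | [Li+].[O-]C1=C[C@H](c2ccc(OC)cc2)c2c(OC)c(OC)c(OC)c(OC)c2O1 | intermediate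
10 | (3R,3′R,4R,4′R)-5,5′,6′,7,7′,8′-hexamethoxy-4,4′-bis(4-methoxyphenyl)-[3,3′-bichromane]-2,2′-dione (trans,trans) | O=C1Oc2cc(OC)cc(OC)c2[C@@H](c2ccc(OC)cc2)[C@@H]1[C@@H]1C(=O)Oc2c(OC)c(OC)c(OC)c(OC)c2[C@H]1c1ccc(OC)cc1 | intermediate
11 | dilithium (4R,4′R)-5,5′,6′,7,7′,8′-hexamethoxy-4,4′-bis(4-methoxyphenyl)-4H,4′H-[3,3′-bichromene]-2,2′-diolate | [Li+].[Li+].[O-]C1=C(C2=C([O-])Oc3c(OC)c(OC)c(OC)c(OC)c3[C@H]2c2ccc(OC)cc2)[C@H](c2ccc(OC)cc2)c2c(OC)cc(OC)cc2O1 | intermediate
12 | (3S,3′S,4R,4′R)-5,5′,6′,7,7′,8′-hexamethoxy-4,4′-bis(4-methoxyphenyl)-[3,3′-bichromane]-2,2′-dione (cis,cis) | O=C1Oc2cc(OC)cc(OC)c2[C@@H](c2ccc(OC)cc2)[C@H]1[C@H]1C(=O)Oc2c(OC)c(OC)c(OC)c(OC)c2[C@H]1c1ccc(OC)cc1 | intermediate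
13 | octakis(dibromoboryl) ether of 14 (idealised aryl borate stage before hydrolysis, configuration as in 12) | O=C1Oc2cc(OB(Br)Br)cc(OB(Br)Br)c2[C@@H](c2ccc(OB(Br)Br)cc2)[C@H]1[C@H]1C(=O)Oc2c(OB(Br)Br)c(OB(Br)Br)c(OB(Br)Br)c(OB(Br)Br)c2[C@H]1c1ccc(OB(Br)Br)cc1 | intermediate
14 | (3S,3′S,4R,4′R)-5,5′,6′,7,7′,8′-hexahydroxy-4,4′-bis(4-hydroxyphenyl)-[3,3′-bichromane]-2,2′-dione | O=C1Oc2cc(O)cc(O)c2[C@@H](c2ccc(O)cc2)[C@H]1[C@H]1C(=O)Oc2c(O)c(O)c(O)c(O)c2[C@H]1c1ccc(O)cc1 | target

## Step count and risks

Total step count: 6. Longest linear sequence: 6 steps (1 to 3 to 4 to 7 to 10 to 12 to 14).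

Least certain steps:

Step 5 (key step). What may go wrong: the second deprotonation at the hindered tertiary α-carbon may be incomplete, proton exchange between product and unquenched enolate during the quench would drift the mixture toward trans, and the aryl-lactone enolate may open to a ketene that the amine captures. Fallback: from 10, the bis-enolate 11 would be oxidised in the flask with iodine (vicinal diester dianion to alkene) to (E,4R,4′R)-5,5′,6′,7,7′,8′-hexamethoxy-4,4′-bis(4-methoxyphenyl)-[3,3′-bichromanylidene]-2,2′-dione F1. In F1 both aryl groups stand on the same face of the tetrasubstituted C3=C3′ bond. Hydrogenation of F1 (H2, 50 bar, PtO2, EtOAc) should add both hydrogens syn from the open face and so return to the route at 12.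

Step 4. What may go wrong: statistical partition of the two enolates into homo- and cross-dimers, and slow combination of two hindered α-carbons with competing reduction back to the monomers. Fallback: a union with matched polarity. 7 would be brominated through its enolate (LiN(SiMe3)2, then NBS, THF, −78 °C) to (3S,4R)-3-bromo-5,6,7,8-tetramethoxy-4-(4-methoxyphenyl)chroman-2-one F2. 3 would be silylated (LiN(SiMe3)2, Me3SiCl) to (4R)-5,7-dimethoxy-4-(4-methoxyphenyl)-2-(trimethylsilyloxy)-4H-chromene F3. Visible-light irradiation of F2 with excess F3 and Ir(ppy)3 (radical–polar crossover alkylation of an enol silane by an α-bromo carbonyl compound) should join the electrophilic α-lactone radical from F2 to the electron-rich ketene acetal carbon of F3 only, and comes back to the route at 10.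

Step 3. What may go wrong: protodebromination instead of C–O bond formation at the two doubly ortho-substituted positions, or a stalled second substitution. Fallback: the C–O bonds would be made by oxidation of C–B bonds. From 4, Miyaura borylation (B2pin2, Pd(OAc)2, SPhos, KOAc, dioxane, 90 °C) would give (4R)-5,7-dimethoxy-4-(4-methoxyphenyl)-6,8-bis(4,4,5,5-tetramethyl-1,3,2-dioxaborolan-2-yl)chroman-2-one F4. Oxidation (NaBO3·4H2O, THF/H2O, then mild acid) would give (4R)-6,8-dihydroxy-5,7-dimethoxy-4-(4-methoxyphenyl)chroman-2-one F5, and O-methylation (MeI, K2CO3, acetone) returns to the route at 7.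

Step 1. What may go wrong: slow insertion at C4 next to the peri methoxy group on an electron-rich coumarin, so that protodeboronation of 2 outruns the addition, and loss of enantioselectivity at the higher temperature then needed. Fallback: the stereocentre would be set by hydride delivery instead of aryl delivery. From 1 and 2, an oxidative Heck reaction (Pd(OAc)2, 1,10-phenanthroline, O2, DMF) would give 5,7-dimethoxy-4-(4-methoxyphenyl)-2H-chromen-2-one F6. Copper hydride asymmetric conjugate reduction of F6 (Cu(OAc)2·H2O, DTBM-Segphos in the enantiomer that gives the 4R product, (EtO)2MeSiH, t-BuOH, toluene) returns to the route at 3.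

Step 6. What may go wrong: acid-promoted enolisation and epimerisation at C3/C3′ during the long exposure needed to cleave eight ethers, and air oxidation of ring B on work-up. Fallback: the order of deprotection and stereocontrol would be reversed. From 10, BBr3 would first give (3R,3′R,4R,4′R)-5,5′,6′,7,7′,8′-hexahydroxy-4,4′-bis(4-hydroxyphenyl)-[3,3′-bichromane]-2,2′-dione F7, where epimerisation is of no consequence. Excess LiN(SiMe3)2 and Me3SiCl would convert F7 in the flask into the decakis(trimethylsilyl) bis(ketene acetal) F8. Kinetic protodesilylation of F8 (AcOH, MeOH, THF, −78 to 0 °C) should protonate C3 and C3′ anti to the aryl groups and free the phenols, arriving directly at 14.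

## Further compounds

F1 | step 5 | (E,4R,4′R)-5,5′,6′,7,7′,8′-hexamethoxy-4,4′-bis(4-methoxyphenyl)-[3,3′-bichromanylidene]-2,2′-dione | O=C1Oc2cc(OC)cc(OC)c2[C@@H](c2ccc(OC)cc2)/C1=C1\C(=O)Oc2c(OC)c(OC)c(OC)c(OC)c2[C@H]1c1ccc(OC)cc1
F2 | step 4 | (3S,4R)-3-bromo-5,6,7,8-tetramethoxy-4-(4-methoxyphenyl)chroman-2-one | O=C1Oc2c(OC)c(OC)c(OC)c(OC)c2[C@@H](c2ccc(OC)cc2)[C@@H]1Br
F3 | step 4 | (4R)-5,7-dimethoxy-4-(4-methoxyphenyl)-2-(trimethylsilyloxy)-4H-chromene | C[Si](C)(C)OC1=C[C@H](c2ccc(OC)cc2)c2c(OC)cc(OC)cc2O1
F4 | step 3 | (4R)-5,7-dimethoxy-4-(4-methoxyphenyl)-6,8-bis(4,4,5,5-tetramethyl-1,3,2-dioxaborolan-2-yl)chroman-2-one | O=C1Oc2c(B3OC(C)(C)C(C)(C)O3)c(OC)c(B3OC(C)(C)C(C)(C)O3)c(OC)c2[C@@H](c2ccc(OC)cc2)C1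
F5 | step 3 | (4R)-6,8-dihydroxy-5,7-dimethoxy-4-(4-methoxyphenyl)chroman-2-one | O=C1Oc2c(O)c(OC)c(O)c(OC)c2[C@@H](c2ccc(OC)cc2)C1
F6 | step 1 | 5,7-dimethoxy-4-(4-methoxyphenyl)-2H-chromen-2-one | COc1ccc(cc1)C1=CC(=O)Oc2cc(OC)cc(OC)c12
F7 | step 6 | (3R,3′R,4R,4′R)-5,5′,6′,7,7′,8′-hexahydroxy-4,4′-bis(4-hydroxyphenyl)-[3,3′-bichromane]-2,2′-dione | O=C1Oc2cc(O)cc(O)c2[C@@H](c2ccc(O)cc2)[C@@H]1[C@@H]1C(=O)Oc2c(O)c(O)c(O)c(O)c2[C@H]1c1ccc(O)cc1
F8 | step 6 | (4R,4′R)-2,2′,5,5′,6′,7,7′,8′-octakis(trimethylsilyloxy)-4,4′-bis[4-(trimethylsilyloxy)phenyl]-4H,4′H-3,3′-bichromene | C[Si](C)(C)OC1=C(C2=C(O[Si](C)(C)C)Oc3c(O[Si](C)(C)C)c(O[Si](C)(C)C)c(O[Si](C)(C)C)c(O[Si](C)(C)C)c3[C@H]2c2ccc(O[Si](C)(C)C)cc2)[C@H](c2ccc(O[Si](C)(C)C)cc2)c2c(O[Si](C)(C)C)cc(O[Si](C)(C)C)cc2O1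
A1 | alternative 1 | (2E,3E)-2,3-bis(4-hydroxybenzylidene)succinic acid | O=C(O)/C(=C/c1ccc(O)cc1)/C(=C\c1ccc(O)cc1)C(=O)O
A2 | alternative 2 | 5,5′,6′,7,7′,8′-hexamethoxy-4,4′-bis(4-methoxyphenyl)-2H,2′H-[3,3′-bichromene]-2,2′-dione | COc1ccc(cc1)C1=C(C2=C(c3ccc(OC)cc3)c3c(OC)c(OC)c(OC)c(OC)c3OC2=O)C(=O)Oc2cc(OC)cc(OC)c12
A3 | alternative 3 | (6E)-3,5-dimethoxy-6-(4-methoxybenzylidene)cyclohexa-2,4-dien-1-one | COC1=CC(=O)/C(=C/c2ccc(OC)cc2)C(OC)=C1
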